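The oxolane (O1, C2–C5) is disconnected at C2–C3, the bond between the aryl-bearing O–CH carbon and its methyl-bearing neighbour; with the C3 methyl carried as a formyl group this is an aldol bond to an O-benzylic oxocarbenium ion. One catalytic syn-crotylboration sets C4 and C5 (methyl and aryl cis). The precursor is an acyclic aldehyde whose C5 oxygen holds the second aryl aldehyde as a mixed methyl acetal. In one operation a silyl enol ether and the oxocarbenium ion are generated and close the ring at C2–C3, relaying C4/C5 to both new stereocentres (aryls 2,5-cis, C3 substituent trans to both neighbours). Formyl-to-methyl reduction and detosylation follow.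

Key step: step 7

Remark: ArTs = 3,5-dimethoxy-4-(4-methylbenzenesulfonyloxy)phenyl; oxolane numbering is O1, C2 (aryl carbon that becomes the electrophile in step 7), C3, C4, C5 (aryl carbon from the crotylation).

Assumption: the (R)-configured phosphoric acid of step 2 is taken to deliver the crotyl group to the Re face of the aryl aldehyde, as it does in allylborations of aryl aldehydes; if the alcohol proved to be the enantiomer, the (S)-catalyst would be used.

Step 1
Reactants: 1 syringaldehyde (4-hydroxy-3,5-dimethoxybenzaldehyde)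
Product: 2 4-formyl-2,6-dimethoxyphenyl 4-methylbenzenesulfonate (ArTs–CHO)
Conditions: TsCl, Et3N, 4-(dimethylamino)pyridine (cat.), CH2Cl2, 0 °C → rt
Reagents that add atoms: p-toluenesulfonyl chloride, Cc1ccc(cc1)S(=O)(=O)Cl
Why: Sulfonylation of the phenol; the tosylate should survive every later step, makes both aryl rings electron-poor so that benzylic C–O bonds do not ionise under Lewis acid, and is removable by hydroxide at the end.

Step 2
Reactants: 2 4-formyl-2,6-dimethoxyphenyl 4-methylbenzenesulfonate; 3 (Z)-crotylboronic acid pinacol ester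
Product: 5 (1R,2S)-1-ArTs-2-methylbut-3-en-1-ol, via borate ester 4 (not isolated)
Conditions: (R)-3,3'-bis(2,4,6-triisopropylphenyl)-1,1'-binaphthyl-2,2'-diyl hydrogen phosphate (5 mol%), toluene, −30 °C; aq. NaHCO3 work-up
Reagents that add atoms: none
Why: Chiral phosphoric acid-catalysed asymmetric crotylboration through a closed chair-like transition state, in which the (Z)-crotyl geometry fixes the syn relationship of hydroxyl and methyl and the catalyst selects the aldehyde face, so that C1 (R) and C2 (S) are set together.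

Step 3
Reactants: 2 4-formyl-2,6-dimethoxyphenyl 4-methylbenzenesulfonate
Product: 6 4-(dimethoxymethyl)-2,6-dimethoxyphenyl 4-methylbenzenesulfonate (ArTs–CH(OMe)2)
Conditions: HC(OMe)3, TsOH·H2O (cat.), MeOH, rt
Reagents that add atoms: trimethyl orthoformate, COC(OC)OC; methanol, CO
Why: Acid-catalysed acetalisation driven by the orthoformate as water scavenger; no stereocentre is formed.

Step 4
Reactants: 6 4-(dimethoxymethyl)-2,6-dimethoxyphenyl 4-methylbenzenesulfonate; 5 (1R,2S)-1-ArTs-2-methylbut-3-en-1-ol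
Product: 8 mixed acetal ArTs–CH(OMe)–O–[(1R,2S)-1-ArTs-2-methylbut-3-en-1-yl] (both acetal epimers), via chloro ether 7 (not isolated)
Conditions: 6, AcCl, ZnBr2 (cat.), CH2Cl2, rt; then 5, i-Pr2NEt, 0 °C → rt
Reagents that add atoms: none
Why: Zinc-halide-catalysed exchange of one methoxy group for chloride gives the reactive α-chloro ether 7, which O-alkylates the secondary alcohol under amine base (Williamson-type mixed acetal formation); the acetal carbon forms as both epimers, which is irrelevant because it becomes planar in step 7.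

Step 5
Reactants: 8 mixed acetal ArTs–CH(OMe)–O–[(1R,2S)-1-ArTs-2-methylbut-3-en-1-yl]
Product: 10 (3S,4R)-4-ArTs-4-[ArTs(methoxy)methoxy]-3-methylbutan-1-ol, via alkylborane 9 (not isolated)
Conditions: 9-BBN, THF, 0 °C → rt; then aq. NaOH, H2O2, 0 °C
Reagents that add atoms: hydrogen peroxide, OO
Why: Anti-Markovnikov hydroboration of the terminal alkene with the bulky borane and oxidation of the C–B bond (hydroboration–oxidation); acetal and sulfonates should tolerate the cold basic peroxide and no stereocentre is touched.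

Step 6
Reactants: 10 (3S,4R)-4-ArTs-4-[ArTs(methoxy)methoxy]-3-methylbutan-1-ol
Product: 11 (3S,4R)-4-ArTs-4-[ArTs(methoxy)methoxy]-3-methylbutanal
Conditions: Dess–Martin periodinane, NaHCO3, CH2Cl2, 0 °C → rt
Reagents that add atoms: none
Why: Dess–Martin oxidation of the primary alcohol under bicarbonate buffering, which should leave the acid-labile mixed acetal intact; the α-carbon is a CH2 group, so no stereocentre can epimerise.

Step 7
Reactants: 11 (3S,4R)-4-ArTs-4-[ArTs(methoxy)methoxy]-3-methylbutanal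
Product: 14 (2S,3S,4S,5R)-2,5-bis(ArTs)-4-methyloxolane-3-carbaldehyde, via silyl enol ether 12 (not isolated), via oxocarbenium triflate 13 (not isolated)
Conditions: i-Pr2NEt (1.5 equiv), Me3SiOTf (1.2 equiv), CH2Cl2 (0.02 M), −78 → 0 °C; then −78 °C, Me3SiOTf (0.8 equiv), −78 → −30 °C; aq. NaHCO3
Reagents that add atoms: none
Why: Intramolecular Mukaiyama aldol-type addition to an acetal: amine-assisted silylation turns the aldehyde into silyl enol ether 12, further Me3SiOTf removes the less hindered methoxy group of the mixed acetal as Me3SiOMe, and the resulting (E)-oxocarbenium ion 13 is attacked at its carbon (C2) by the enol β-carbon (C3), after which loss of the silyl group releases the aldehyde and the silyl triflate. The closest known reactions are the Lewis-acid ring contraction of 4,5-dihydro-1,3-dioxepines (cyclic vinyl acetals) to oxolane-3-carbaldehydes and Prins-type condensations of 4-hydroxy enol derivatives with aldehydes, which pass through the same tethered oxocarbenium–enol pair. The oxolane is closed in the 5-(enolexo)-endo-trig mode, the O+=C2 bond lying inside the new ring and the enol C=C outside it. C2 is controlled by C5: the C5–H bond eclipses the plane of the (E)-oxocarbenium ion to avoid allylic 1,3-strain, the tether then reaches only one face, and the two aryl groups should come out cis; C3 is controlled by C4 and C2, the enol carbon staying anti to the C4 methyl and the C2 aryl group, and a minor C3 epimer can equilibrate through the enol to this aldehyde, which is trans to both neighbours. The step needs ionisation at the methoxy rather than the secondary alkoxy oxygen and retention of configuration at benzylic C5: the first rests on the smaller, more basic methoxy group, the second on the electron-withdrawing sulfonyloxy groups, which suppress benzylic ionisation and oxonia-Cope scrambling.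

Step 8
Reactants: 14 (2S,3S,4S,5R)-2,5-bis(ArTs)-4-methyloxolane-3-carbaldehyde
Product: 16 (2S,3S,4S,5R)-2,5-bis(ArTs)-3,4-dimethyloxolane, via tosylhydrazone 15 (not isolated)
Conditions: TsNHNH2, EtOH, rt; evaporate; catecholborane, CHCl3, 0 °C; then NaOAc·3H2O, 60 °C
Reagents that add atoms: none
Why: Condensation to the tosylhydrazone, hydride reduction of its C=N bond and acetate-induced loss of sulfinate and dinitrogen from the diazene (Caglioti-type tosylhydrazone reduction with catecholborane) should convert CHO into CH3 under nearly neutral conditions without touching C3, whose configuration is in any case the thermodynamically preferred one.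

Step 9
Reactants: 16 (2S,3S,4S,5R)-2,5-bis(ArTs)-3,4-dimethyloxolane
Product: 17 4,4'-[(2S,3S,4S,5R)-3,4-dimethyloxolane-2,5-diyl]bis(2,6-dimethoxyphenol) (target)
Conditions: KOH, MeOH/THF/H2O, 65 °C, under N2; then aq. NH4Cl
Reagents that add atoms: none
Why: Hydroxide attacks sulfur of both aryl sulfonates (S–O cleavage, saponification of sulfonate esters) and releases the two phenols; the four ring stereocentres carry no acidic hydrogen and are not affected by base.

Compound list
1 | syringaldehyde (4-hydroxy-3,5-dimethoxybenzaldehyde) | O=Cc1cc(OC)c(O)c(OC)c1 | starting material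
2 | 4-formyl-2,6-dimethoxyphenyl 4-methylbenzenesulfonate | O=Cc1cc(OC)c(OS(=O)(=O)c2ccc(C)cc2)c(OC)c1 | intermediate
3 | (Z)-crotylboronic acid pinacol ester, (Z)-2-(but-2-en-1-yl)-4,4,5,5-tetramethyl-1,3,2-dioxaborolane | C/C=C\CB1OC(C)(C)C(C)(C)O1 | starting material
4 | pinacol borate ester of alcohol 5, 2-{[(1R,2S)-1-ArTs-2-methylbut-3-en-1-yl]oxy}-4,4,5,5-tetramethyl-1,3,2-dioxaborolane | C=C[C@H](C)[C@@H](OB1OC(C)(C)C(C)(C)O1)c2cc(OC)c(OS(=O)(=O)c3ccc(C)cc3)c(OC)c2 | intermediate
5 | (1R,2S)-1-ArTs-2-methylbut-3-en-1-ol (syn) | C=C[C@H](C)[C@@H](O)c1cc(OC)c(OS(=O)(=O)c2ccc(C)cc2)c(OC)c1 | intermediate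
6 | 4-(dimethoxymethyl)-2,6-dimethoxyphenyl 4-methylbenzenesulfonate | COC(OC)c1cc(OC)c(OS(=O)(=O)c2ccc(C)cc2)c(OC)c1 | intermediate
7 | 4-[chloro(methoxy)methyl]-2,6-dimethoxyphenyl 4-methylbenzenesulfonate (racemic) | COC(Cl)c1cc(OC)c(OS(=O)(=O)c2ccc(C)cc2)c(OC)c1 | intermediate
8 | mixed acetal ArTs–CH(OMe)–O–[(1R,2S)-1-ArTs-2-methylbut-3-en-1-yl], both epimers at the acetal carbon | C=C[C@H](C)[C@@H](OC(OC)c1cc(OC)c(OS(=O)(=O)c2ccc(C)cc2)c(OC)c1)c3cc(OC)c(OS(=O)(=O)c4ccc(C)cc4)c(OC)c3 | intermediate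
9 | 9-[(3S,4R)-4-ArTs-4-(ArTs(methoxy)methoxy)-3-methylbutyl]-9-borabicyclo[3.3.1]nonane | C1CCC2CCCC1B2CC[C@H](C)[C@@H](OC(OC)c3cc(OC)c(OS(=O)(=O)c4ccc(C)cc4)c(OC)c3)c5cc(OC)c(OS(=O)(=O)c6ccc(C)cc6)c(OC)c5 | intermediate
10 | (3S,4R)-4-ArTs-4-[ArTs(methoxy)methoxy]-3-methylbutan-1-ol, both acetal epimers | OCC[C@H](C)[C@@H](OC(OC)c1cc(OC)c(OS(=O)(=O)c2ccc(C)cc2)c(OC)c1)c3cc(OC)c(OS(=O)(=O)c4ccc(C)cc4)c(OC)c3 | intermediate
11 | (3S,4R)-4-ArTs-4-[ArTs(methoxy)methoxy]-3-methylbutanal, both acetal epimers | O=CC[C@H](C)[C@@H](OC(OC)c1cc(OC)c(OS(=O)(=O)c2ccc(C)cc2)c(OC)c1)c3cc(OC)c(OS(=O)(=O)c4ccc(C)cc4)c(OC)c3 | intermediate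
12 | trimethylsilyl enol ether of 11, {[(3S,4R)-4-ArTs-4-(ArTs(methoxy)methoxy)-3-methylbut-1-en-1-yl]oxy}trimethylsilane (E/Z) | C[Si](C)(C)OC=C[C@H](C)[C@@H](OC(OC)c1cc(OC)c(OS(=O)(=O)c2ccc(C)cc2)c(OC)c1)c3cc(OC)c(OS(=O)(=O)c4ccc(C)cc4)c(OC)c3 | intermediate
13 | (E)-oxocarbenium triflate, (E)-(ArTs-methylidene)[(1R,2S)-1-ArTs-2-methyl-4-(trimethylsilyloxy)but-3-en-1-yl]oxonium trifluoromethanesulfonate | C[Si](C)(C)OC=C[C@H](C)[C@@H](/[O+]=C/c1cc(OC)c(OS(=O)(=O)c2ccc(C)cc2)c(OC)c1)c3cc(OC)c(OS(=O)(=O)c4ccc(C)cc4)c(OC)c3.[O-]S(=O)(=O)C(F)(F)F | intermediate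
14 | (2S,3S,4S,5R)-2,5-bis(ArTs)-4-methyloxolane-3-carbaldehyde | COc1cc(cc(OC)c1OS(=O)(=O)c2ccc(C)cc2)[C@H]3O[C@@H](c4cc(OC)c(OS(=O)(=O)c5ccc(C)cc5)c(OC)c4)[C@@H](C)[C@@H]3C=O | intermediate
15 | 4-methylbenzenesulfonohydrazone of aldehyde 14 (ring configuration as in 14) | COc1cc(cc(OC)c1OS(=O)(=O)c2ccc(C)cc2)[C@H]3O[C@@H](c4cc(OC)c(OS(=O)(=O)c5ccc(C)cc5)c(OC)c4)[C@@H](C)[C@@H]3C=NNS(=O)(=O)c6ccc(C)cc6 | intermediate
16 | (2S,3S,4S,5R)-2,5-bis(ArTs)-3,4-dimethyloxolane | COc1cc(cc(OC)c1OS(=O)(=O)c2ccc(C)cc2)[C@H]3O[C@@H](c4cc(OC)c(OS(=O)(=O)c5ccc(C)cc5)c(OC)c4)[C@@H](C)[C@@H]3C | intermediate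
17 | 4,4'-[(2S,3S,4S,5R)-3,4-dimethyloxolane-2,5-diyl]bis(2,6-dimethoxyphenol) | COc1cc(cc(OC)c1O)[C@H]2O[C@@H](c3cc(OC)c(O)c(OC)c3)[C@@H](C)[C@@H]2C | target

Total step count: 9. Longest linear sequence: 8 steps (steps 1, 2, 4, 5, 6, 7, 8, 9); step 3 is a one-step branch from 2.

Steps most likely to fail

Step 7. The free aldehyde may exchange with the mixed acetal (expelling aldehyde 2 and leaving a 2-methoxyoxolane), or the transient silyl enol ether may react intermolecularly before the ring closes. The fallback sets out from 11: O-acetylation of the enolate (Ac2O, Et3N, 4-(dimethylamino)pyridine, 60 °C) should give the isolable enol ester (3S,4R)-4-ArTs-4-[ArTs(methoxy)methoxy]-3-methylbut-1-en-1-yl acetate F1, which no longer carries a carbonyl group. Ionisation of the acetal (SnBr4 or Me3SiOTf, 2,6-di-tert-butyl-4-methylpyridine, CH2Cl2, −78 °C) then lets the enol acetate attack the oxocarbenium ion, the acetyl group leaving with the methoxy group as methyl acetate, and the route is rejoined at 14.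

Step 4. The moisture-sensitive chloro ether 7 may hydrolyse, and O-alkylation of the hindered, electron-poor benzylic alcohol may be slow, returning aldehyde 2 and unchanged alcohol. The fallback sets out from 5: silylation (Me3SiCl, imidazole, CH2Cl2) gives [(1R,2S)-1-ArTs-2-methylbut-3-en-1-yl]oxy(trimethyl)silane F2, which undergoes acid-catalysed acetal exchange with dimethyl acetal 6 (Me3SiOTf cat., CH2Cl2, −78 °C, pyridine quench) and comes back to the route at 8.

Step 8. The ring may open by β-elimination of the ring oxygen from the hydrazone stage, or the diazene may collapse incompletely. The fallback sets out from 14: reduction (NaBH4, MeOH, 0 °C) gives [(2S,3R,4S,5R)-2,5-bis(ArTs)-4-methyloxolan-3-yl]methanol F3, Appel-type iodination (I2, PPh3, imidazole, CH2Cl2) gives (2S,3S,4S,5R)-2,5-bis(ArTs)-3-(iodomethyl)-4-methyloxolane F4, and radical dehalogenation (Bu3SnH, azobisisobutyronitrile, toluene, 80 °C) returns to the route at 16.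

Further compounds
F1 | step 7 | (3S,4R)-4-ArTs-4-[ArTs(methoxy)methoxy]-3-methylbut-1-en-1-yl acetate (E/Z, both acetal epimers) | CC(=O)OC=C[C@H](C)[C@@H](OC(OC)c1cc(OC)c(OS(=O)(=O)c2ccc(C)cc2)c(OC)c1)c3cc(OC)c(OS(=O)(=O)c4ccc(C)cc4)c(OC)c3
F2 | step 4 | [(1R,2S)-1-ArTs-2-methylbut-3-en-1-yl]oxy(trimethyl)silane | C=C[C@H](C)[C@@H](O[Si](C)(C)C)c1cc(OC)c(OS(=O)(=O)c2ccc(C)cc2)c(OC)c1
F3 | step 8 | [(2S,3R,4S,5R)-2,5-bis(ArTs)-4-methyloxolan-3-yl]methanol | COc1cc(cc(OC)c1OS(=O)(=O)c2ccc(C)cc2)[C@H]3O[C@@H](c4cc(OC)c(OS(=O)(=O)c5ccc(C)cc5)c(OC)c4)[C@@H](C)[C@@H]3CO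
F4 | step 8 | (2S,3S,4S,5R)-2,5-bis(ArTs)-3-(iodomethyl)-4-methyloxolane | COc1cc(cc(OC)c1OS(=O)(=O)c2ccc(C)cc2)[C@H]3O[C@@H](c4cc(OC)c(OS(=O)(=O)c5ccc(C)cc5)c(OC)c4)[C@@H](C)[C@@H]3CI
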